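A direct plan would build ring A onto a quinone-derived ring B by a catalytic asymmetric Diels–Alder reaction of 2,6-dimethyl-1,4-benzoquinone A1 with the silyloxy diene (E)-tert-butyldimethyl(penta-2,4-dien-1-yloxy)silane A2. It would then trim the cis-fused ene-dione adduct A3 to the C9 enol triflate A4, attach the side chain by B-alkyl Suzuki coupling to give the C4–H ester A5, and finish with C4 methylation, desilylation and acetylation.
Its weakest parts would be:
(1) The repair of A3: the cycloaddition of A1 with A2 delivers a cis ring fusion, so hydrogenation and base epimerisation to the trans fusion only correct what it gives, and they open a run-up of about ten steps to the simple triflate A4.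
(2) The C4 quaternary centre: the configuration set at C4 in the cycloaddition would be discarded and made again at the very end by methylation of an ester enolate of A5. Facial control would rest on one 1,3-diaxial methyl group, and a C4 epimer would be hard to remove.
(3) The late sp3–sp2 coupling at C9: it has to make a tetrasubstituted alkene carbon next to the quaternary C10, where slow transmetalation and β-hydride loss would cost material at the most valuable stage.

Retrosynthetic overview of the new route
The new route cuts C4–C5 and C9–C10 at once: one radical cascade of an acyclic α-bromo β-keto ester closes ring A, then ring B, and sets C4, C5 and C10 together under control of an 8-phenylmenthyl ester.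
The cascade ends on a C8=C9=C11 allene, so the tetrasubstituted C8=C9 alkene of ring B appears in its final place with the whole side chain (C11–C16) already attached.
The acyclic precursor would come from dehydrolinalool (C1, C5–C11, C17, C20), a C5 allylic bromide (C12–C16) and a 2-methylacetoacetate (C2–C4, C18, C19) by alkyne allylation, propargylic alcohol-to-allene reduction and dianion alkylation.
By design there is no cis-to-trans correction, no late C4 alkylation and no coupling at the hindered C9; after the key step only C3 is deoxygenated and the C19 ester is turned into the acid.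
Key step: step 10

Assumptions: (a) The (−)-8-phenylmenthyl ester is taken to shield the face of the C4 radical that leads to the (5R,10S) series; should the sense prove opposite, the (+)-auxiliary would be used with no other change. (b) Dehydrolinalool is used as the racemate; its stereocentre becomes the allene axis, whose configuration is lost in the cyclisation.

Step 1
Reactants: 1 3,7-dimethyloct-6-en-1-yn-3-ol (dehydrolinalool)
Product: 2 (2E)-2,6-dimethyloct-2-en-7-yne-1,6-diol
Conditions: SeO2 (0.2 equiv), t-BuOOH (2.5 equiv), salicylic acid (0.1 equiv), CH2Cl2, rt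
Reagents that add atoms: tert-butyl hydroperoxide, CC(C)(C)OO
Why: Catalytic SeO2 with t-BuOOH should oxidise only the E methyl group of the trisubstituted alkene (Riley-type allylic oxidation by ene reaction and [2,3]-shift), giving the E allylic alcohol that becomes C1, while the alkyne and the tertiary alcohol are left alone.

Step 2
Reactants: 3 3-methylbut-2-en-1-yl benzoate (prenyl benzoate)
Product: 4 (2E)-4-hydroxy-3-methylbut-2-en-1-yl benzoate
Conditions: SeO2 (0.2 equiv), t-BuOOH (2.5 equiv), salicylic acid (0.1 equiv), CH2Cl2, rt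
Reagents that add atoms: tert-butyl hydroperoxide, CC(C)(C)OO
Why: The same E-selective allylic oxidation (Riley oxidation) should hydroxylate the methyl group trans to the CH2O substituent and so fix the E geometry of the later C13=C14 alkene.

Step 3
Reactants: 4 (2E)-4-hydroxy-3-methylbut-2-en-1-yl benzoate
Product: 5 (2E)-4-bromo-3-methylbut-2-en-1-yl benzoate
Conditions: CBr4, PPh3, CH2Cl2, 0 °C
Reagents that add atoms: carbon tetrabromide, BrC(Br)(Br)Br
Why: The Appel reaction converts the primary allylic alcohol into the bromide under neutral conditions, without allylic transposition or loss of the E geometry.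

Step 4
Reactants: 2 (2E)-2,6-dimethyloct-2-en-7-yne-1,6-diol; 5 (2E)-4-bromo-3-methylbut-2-en-1-yl benzoate
Product: 6 (2E,10E)-7,12-dihydroxy-3,7,11-trimethyldodeca-2,10-dien-5-yn-1-yl benzoate
Conditions: CuI (20 mol %), Cs2CO3 (1.5 equiv), Bu4NI (10 mol %), DMF, rt
Reagents that add atoms: none
Why: The copper acetylide formed under carbonate should displace the primary allylic bromide at its α-carbon (copper-catalysed allylation of a terminal alkyne), forming C11–C12 as a skipped enyne with the E alkene retained and the free hydroxyl groups and the benzoate tolerated.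

Step 5
Reactants: 6 (2E,10E)-7,12-dihydroxy-3,7,11-trimethyldodeca-2,10-dien-5-yn-1-yl benzoate
Product: 8 (2E,10E)-12-hydroxy-3,7,11-trimethyldodeca-2,5,6,10-tetraen-1-yl benzoate, via bis(chloromagnesium) alkoxide 7 (not isolated)
Conditions: EtMgCl (2.0 equiv), THF, −40 °C; then Cp2Zr(H)Cl (2.5 equiv), THF/PhMe, −40 °C to rt; H2O
Reagents that add atoms: none
Why: Alkoxide-directed hydrozirconation should place zirconium on C9 and hydrogen on C11, and β-elimination of the zirconium alkoxide then gives the trisubstituted allene (hydrozirconation–elimination of a propargylic alcohol, a formal SN2′ reduction); the allene axis forms as a racemate, which is of no consequence.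

Step 6
Reactants: 8 (2E,10E)-12-hydroxy-3,7,11-trimethyldodeca-2,5,6,10-tetraen-1-yl benzoate
Product: 9 (2E,10E)-12-bromo-3,7,11-trimethyldodeca-2,5,6,10-tetraen-1-yl benzoate
Conditions: CBr4, PPh3, CH2Cl2, −20 °C
Reagents that add atoms: carbon tetrabromide, BrC(Br)(Br)Br
Why: The Appel reaction again converts the primary allylic alcohol into the bromide under neutral conditions that leave the allene, the alkenes and the benzoate intact.

Step 7
Reactants: 10 methyl 2-methyl-3-oxobutanoate; 11 (1R,2S,5R)-5-methyl-2-(2-phenylpropan-2-yl)cyclohexan-1-ol ((−)-8-phenylmenthol)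
Product: 12 (1R,2S,5R)-8-phenylmenthyl 2-methyl-3-oxobutanoate
Conditions: DMAP (0.3 equiv), PhMe, reflux, 4 Å molecular sieves
Reagents that add atoms: none
Why: DMAP-catalysed transesterification of a β-keto ester exchanges methanol for the hindered secondary alcohol when the methanol is removed, and the configuration of the auxiliary is not touched.

Step 8
Reactants: 12 (1R,2S,5R)-8-phenylmenthyl 2-methyl-3-oxobutanoate; 9 (2E,10E)-12-bromo-3,7,11-trimethyldodeca-2,5,6,10-tetraen-1-yl benzoate
Product: 14 (1R,2S,5R)-8-phenylmenthyl (6E,14E)-16-(benzoyloxy)-2,6,10,14-tetramethyl-3-oxohexadeca-6,10,11,14-tetraenoate, via sodium lithium dianion 13 (not isolated)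
Conditions: 12 (1.2 equiv), NaH (1.2 equiv), THF, 0 °C; n-BuLi (1.2 equiv), 0 °C; then 9, −78 to 0 °C; AcOH
Reagents that add atoms: none
Why: The dianion of the β-keto ester reacts only at its more basic terminal γ-carbon with the primary allylic bromide (dianion alkylation of an acetoacetate), which forms C1–C2 and, at low temperature, should leave the allene, the E alkenes and the benzoate untouched.

Step 9
Reactants: 14 (1R,2S,5R)-8-phenylmenthyl (6E,14E)-16-(benzoyloxy)-2,6,10,14-tetramethyl-3-oxohexadeca-6,10,11,14-tetraenoate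
Product: 16 (1R,2S,5R)-8-phenylmenthyl (6E,14E)-16-(benzoyloxy)-2-bromo-2,6,10,14-tetramethyl-3-oxohexadeca-6,10,11,14-tetraenoate, via sodium enolate 15 (not isolated)
Conditions: NaH (1.1 equiv), THF, 0 °C; NBS (1.05 equiv), −78 °C; AcOH
Reagents that add atoms: N-bromosuccinimide, BrN1C(=O)CCC1=O
Why: The sodium enolate is brominated at carbon by NBS at −78 °C far faster than NBS can attack the alkenes or the allene (enolate α-halogenation), and both C4 epimers are usable because C4 becomes planar in the next step.

Step 10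
Reactants: 16 (1R,2S,5R)-8-phenylmenthyl (6E,14E)-16-(benzoyloxy)-2-bromo-2,6,10,14-tetramethyl-3-oxohexadeca-6,10,11,14-tetraenoate
Product: 17 (1R,2S,5R)-8-phenylmenthyl 15-(benzoyloxy)-3-oxolabda-8,13E-dien-19-oate (4β-ester axial; 4α-methyl; 5α-H; 10β-methyl; 4R,5R,10S)
Conditions: Bu3SnH (1.3 equiv) and 2,2′-azobis(4-methoxy-2,4-dimethylvaleronitrile) (0.2 equiv) in PhH, added over 10 h to 16 (0.004 M) in PhH, 30 °C
Reagents that add atoms: none
Why: Proposed new method: the tributyltin radical abstracts bromine from C4, the planar α-keto ester radical adds 6-endo to C5 of the E C5=C10 alkene, the tertiary C10 radical adds 6-endo to the sp carbon C9 of the allene, and the resulting C8–C9–C11 allyl radical takes hydrogen from Bu3SnH at the less hindered C11, which leaves the tetrasubstituted C8=C9 alkene with the full side chain in place. The closest known reaction types are the 6-endo, 6-endo radical polyene cyclisations of α-methyl β-keto esters to trans-decalins (oxidative with Mn(OAc)3, or reductive with tin hydride) and the addition of alkyl radicals to the central carbon of allenes; ending such a cascade on an allene is the new element. Ring A closes by 6-endo-trig attack, since the methyl group on the proximal alkene carbon C10 disfavours 5-exo, and ring B by 6-endo attack on the allene through a chair-like transition state in which sp2 C8 and sp C9 take the place of the usual trisubstituted alkene. C5 and C10 follow from anti addition across the E alkene in a chair–chair arrangement (trans ring fusion); at C4 the ester takes the axial position cis to the C10 methyl, because the alternative would force a methyl–methyl 1,3-diaxial contact; the absolute sense comes from the 8-phenylmenthyl ester, whose phenyl ring covers one face of the radical, and the diastereomer from attack on the other face should be separable by chromatography. The step needs 6-endo over 5-exo closure, attack at C9 and not at C8 (fully substituted) or C11 (a seven-membered cyclic allene), and hydrogen delivery to C11 and not C8; slow addition keeps the tin hydride concentration low enough for both ring closures to precede reduction.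

Step 11
Reactants: 17 (1R,2S,5R)-8-phenylmenthyl 15-(benzoyloxy)-3-oxolabda-8,13E-dien-19-oate
Product: 19 (1R,2S,5R)-8-phenylmenthyl 15-(benzoyloxy)labda-8,13E-dien-19-oate (4S,5R,10S), via C3 tosylhydrazone 18 (not isolated)
Conditions: TsNHNH2 (1.5 equiv), EtOH, 60 °C; then catecholborane (3 equiv), CHCl3, 0 °C to rt; NaOAc·3H2O, reflux
Reagents that add atoms: none
Why: Condensation gives the tosylhydrazone of the only ketone, and hydride addition by catecholborane followed by acetate-triggered loss of sulfinate and dinitrogen leaves a CH2 group at C3 (Caglioti-type hydrazone reduction) without touching the alkenes, the esters or the quaternary C4.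

Step 12
Reactants: 19 (1R,2S,5R)-8-phenylmenthyl 15-(benzoyloxy)labda-8,13E-dien-19-oate
Product: 20 labda-8,13E-diene-15,19-diol (4S,5R,10S)
Conditions: LiAlH4 (4 equiv), THF, 0 °C to reflux; then H2O, aq. NaOH
Reagents that add atoms: none
Why: LiAlH4 reduces the hindered axial ester to the C19 primary alcohol and cleaves the benzoate in the same operation (hydride reduction of esters), which frees the auxiliary alcohol 11 for reuse and affects no stereocentre.

Step 13
Reactants: 20 labda-8,13E-diene-15,19-diol
Product: 21 19-hydroxylabda-8,13E-dien-15-yl acetate (4S,5R,10S)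
Conditions: vinyl acetate (3 equiv), immobilised Candida antarctica lipase B, t-BuOMe, 30 °C
Reagents that add atoms: vinyl acetate, CC(=O)OC=C
Why: Lipase-catalysed transesterification with vinyl acetate should acetylate the unhindered allylic C15 hydroxyl and leave the axial, neopentyl C19 hydroxyl free, because the latter does not fit the active site (enzymatic regioselective acylation).

Step 14
Reactants: 21 19-hydroxylabda-8,13E-dien-15-yl acetate
Product: 23 15-acetoxylabda-8,13E-dien-19-oic acid (target; 4S,5R,10S), via C19 aldehyde 22 (not isolated)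
Conditions: Dess–Martin periodinane (1.3 equiv), NaHCO3, CH2Cl2, 0 °C to rt; then NaClO2, NaH2PO4, 2-methyl-2-butene, t-BuOH/H2O, 0 °C to rt
Reagents that add atoms: sodium chlorite, [Na+].[O-]Cl=O
Why: Dess–Martin oxidation gives the neopentyl aldehyde, which chlorite oxidises to the acid under buffered conditions with 2-methyl-2-butene as hypochlorite scavenger (Pinnick oxidation), so the two alkenes and the allylic acetate survive and the quaternary C4 cannot epimerise.

Compound list
1 | 3,7-dimethyloct-6-en-1-yn-3-ol (dehydrolinalool, racemate) | CC(C)=CCCC(C)(O)C#C | starting material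
2 | (2E)-2,6-dimethyloct-2-en-7-yne-1,6-diol (racemate) | OC/C(C)=C/CCC(C)(O)C#C | intermediate
3 | 3-methylbut-2-en-1-yl benzoate (prenyl benzoate) | CC(C)=CCOC(=O)c1ccccc1 | starting material
4 | (2E)-4-hydroxy-3-methylbut-2-en-1-yl benzoate | OC/C(C)=C/COC(=O)c1ccccc1 | intermediate
5 | (2E)-4-bromo-3-methylbut-2-en-1-yl benzoate | BrC/C(C)=C/COC(=O)c1ccccc1 | intermediate
6 | (2E,10E)-7,12-dihydroxy-3,7,11-trimethyldodeca-2,10-dien-5-yn-1-yl benzoate (racemate) | OC/C(C)=C/CCC(C)(O)C#CC/C(C)=C/COC(=O)c1ccccc1 | intermediate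
7 | bis(chloromagnesium) alkoxide of 6 | Cl[Mg]OC/C(C)=C/CCC(C)(O[Mg]Cl)C#CC/C(C)=C/COC(=O)c1ccccc1 | intermediate
8 | (2E,10E)-12-hydroxy-3,7,11-trimethyldodeca-2,5,6,10-tetraen-1-yl benzoate (racemic allene) | OC/C(C)=C/CCC(C)=C=CC/C(C)=C/COC(=O)c1ccccc1 | intermediate
9 | (2E,10E)-12-bromo-3,7,11-trimethyldodeca-2,5,6,10-tetraen-1-yl benzoate (racemic allene) | BrC/C(C)=C/CCC(C)=C=CC/C(C)=C/COC(=O)c1ccccc1 | intermediate
10 | methyl 2-methyl-3-oxobutanoate | CC(=O)C(C)C(=O)OC | starting material
11 | (1R,2S,5R)-5-methyl-2-(2-phenylpropan-2-yl)cyclohexan-1-ol ((−)-8-phenylmenthol) | O[C@@H]1C[C@H](C)CC[C@H]1C(C)(C)c1ccccc1 | starting material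
12 | (1R,2S,5R)-8-phenylmenthyl 2-methyl-3-oxobutanoate (both C2 epimers) | CC(=O)C(C)C(=O)O[C@@H]1C[C@H](C)CC[C@H]1C(C)(C)c1ccccc1 | intermediate
13 | sodium lithium dianion of 12 | [Na+].[Li+].C=C([O-])C(C)=C([O-])O[C@@H]1C[C@H](C)CC[C@H]1C(C)(C)c1ccccc1 | intermediate
14 | (1R,2S,5R)-8-phenylmenthyl (6E,14E)-16-(benzoyloxy)-2,6,10,14-tetramethyl-3-oxohexadeca-6,10,11,14-tetraenoate (C2 epimers, racemic allene) | O=C(OC/C=C(\C)CC=C=C(C)CC/C=C(\C)CCC(=O)C(C)C(=O)O[C@@H]1C[C@H](C)CC[C@H]1C(C)(C)c1ccccc1)c1ccccc1 | intermediate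
15 | sodium enolate of 14 (enolate geometry not defined) | O=C(OC/C=C(\C)CC=C=C(C)CC/C=C(\C)CCC([O-])=C(C)C(=O)O[C@@H]1C[C@H](C)CC[C@H]1C(C)(C)c1ccccc1)c1ccccc1.[Na+] | intermediate
16 | (1R,2S,5R)-8-phenylmenthyl (6E,14E)-16-(benzoyloxy)-2-bromo-2,6,10,14-tetramethyl-3-oxohexadeca-6,10,11,14-tetraenoate (C2 epimers, racemic allene) | O=C(OC/C=C(\C)CC=C=C(C)CC/C=C(\C)CCC(=O)C(C)(Br)C(=O)O[C@@H]1C[C@H](C)CC[C@H]1C(C)(C)c1ccccc1)c1ccccc1 | intermediate
17 | (1R,2S,5R)-8-phenylmenthyl 15-(benzoyloxy)-3-oxolabda-8,13E-dien-19-oate (4β-ester, 4α-methyl, 5α-H, 10β-methyl; 4R,5R,10S) | O=C(OC/C=C(\C)CCC1=C(C)CC[C@H]2[C@@](C)(C(=O)O[C@@H]3C[C@H](C)CC[C@H]3C(C)(C)c3ccccc3)C(=O)CC[C@]12C)c1ccccc1 | intermediate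
18 | C3 tosylhydrazone of 17 (C=N geometry not defined) | O=C(OC/C=C(\C)CCC1=C(C)CC[C@H]2[C@@](C)(C(=O)O[C@@H]3C[C@H](C)CC[C@H]3C(C)(C)c3ccccc3)C(=NNS(=O)(=O)c3ccc(C)cc3)CC[C@]12C)c1ccccc1 | intermediate
19 | (1R,2S,5R)-8-phenylmenthyl 15-(benzoyloxy)labda-8,13E-dien-19-oate (4S,5R,10S) | O=C(OC/C=C(\C)CCC1=C(C)CC[C@H]2[C@@](C)(C(=O)O[C@@H]3C[C@H](C)CC[C@H]3C(C)(C)c3ccccc3)CCC[C@]12C)c1ccccc1 | intermediate
20 | labda-8,13E-diene-15,19-diol (4S,5R,10S) | OC/C=C(\C)CCC1=C(C)CC[C@H]2[C@@](C)(CO)CCC[C@]12C | intermediate
21 | 19-hydroxylabda-8,13E-dien-15-yl acetate (4S,5R,10S) | CC(=O)OC/C=C(\C)CCC1=C(C)CC[C@H]2[C@@](C)(CO)CCC[C@]12C | intermediate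
22 | 19-oxolabda-8,13E-dien-15-yl acetate (4S,5R,10S) | CC(=O)OC/C=C(\C)CCC1=C(C)CC[C@H]2[C@@](C)(C=O)CCC[C@]12C | intermediate
23 | 15-acetoxylabda-8,13E-dien-19-oic acid (4S,5R,10S) | CC(=O)OC/C=C(\C)CCC1=C(C)CC[C@H]2[C@@](C)(C(=O)O)CCC[C@]12C | target

Total step count: 14. Longest linear sequence: 12 steps (steps 2, 3, 4, 5, 6, 8, 9, 10, 11, 12, 13, 14).

Steps most likely to fail

Step 10 (proposed new method). The cascade could be eroded by hydrogen transfer to the C4 or C10 radical before ring closure, by weak facial control from the auxiliary, or by hydrogen delivery to C8 in place of C11. The fallback uses known reactions and changes the terminating group from the allene to the alkyne. It would set out from 6: Appel bromination of the primary allylic alcohol alone would give (2E,10E)-12-bromo-7-hydroxy-3,7,11-trimethyldodeca-2,10-dien-5-yn-1-yl benzoate F1. Alkylation of dianion 13 (one extra equivalent for the tertiary alkoxide) would give the alkynyl keto ester (1R,2S,5R)-8-phenylmenthyl (6E,14E)-16-(benzoyloxy)-10-hydroxy-2,6,10,14-tetramethyl-3-oxohexadeca-6,14-dien-11-ynoate F2, and NaH/NBS would give its 2-bromo derivative F3. A tin hydride mediated radical cyclisation (6-endo-trig, then 6-exo-dig onto the alkyne, with the vinyl radical reduced by Bu3SnH) would give (1R,2S,5R)-8-phenylmenthyl 15-(benzoyloxy)-8-hydroxy-3-oxolabda-9(11),13E-dien-19-oate F4. Ionic hydrogenation (Et3SiH, BF3·OEt2, CH2Cl2, −78 °C) would ionise the tertiary allylic alcohol and deliver hydride to C11 of the allyl cation, which moves the alkene into the C8=C9 position and returns to the route at 17. The ring fusion of F4 would have to be confirmed, since a 6-exo closure is less strongly biased toward the trans-decalin.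

Step 5. The Grignard base or the zirconium hydride could attack the benzoate, or the elimination to the allene could stall. The fallback replaces the hydrozirconation by a copper hydride SN2′ reduction of a propargylic carbonate, from 6. TBSCl/imidazole would give (2E,10E)-12-(tert-butyldimethylsilyloxy)-7-hydroxy-3,7,11-trimethyldodeca-2,10-dien-5-yn-1-yl benzoate F5. LiN(SiMe3)2 then ClCO2Me would give the tertiary propargylic methyl carbonate (2E,10E)-12-(tert-butyldimethylsilyloxy)-7-(methoxycarbonyloxy)-3,7,11-trimethyldodeca-2,10-dien-5-yn-1-yl benzoate F6. [(Ph3P)CuH]6 in PhMe would deliver hydride to C11 with loss of the carbonate and give (2E,10E)-12-(tert-butyldimethylsilyloxy)-3,7,11-trimethyldodeca-2,5,6,10-tetraen-1-yl benzoate F7, and HF·pyridine would remove the silyl group and return to the route at 8.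

Step 11. Hydrazone formation could be slow or incomplete at the C3 carbonyl, which is flanked by the quaternary C4 with its bulky axial ester. The fallback removes the oxygen by radical deoxygenation of the alcohol, from 17. NaBH4 (MeOH, 0 °C) would give (1R,2S,5R)-8-phenylmenthyl 15-(benzoyloxy)-3-hydroxylabda-8,13E-dien-19-oate F8. PhOC(S)Cl with pyridine and DMAP would give its O-phenyl thionocarbonate (1R,2S,5R)-8-phenylmenthyl 15-(benzoyloxy)-3-(phenoxythiocarbonyloxy)labda-8,13E-dien-19-oate F9 (no alkoxide is formed, which avoids retro-aldol opening). Bu3SnH with AIBN in PhMe at 100 °C (Barton–McCombie deoxygenation) would return to the route at 19.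

Further compounds
F1 | step 10 | (2E,10E)-12-bromo-7-hydroxy-3,7,11-trimethyldodeca-2,10-dien-5-yn-1-yl benzoate | BrC/C(C)=C/CCC(C)(O)C#CC/C(C)=C/COC(=O)c1ccccc1
F2 | step 10 | (1R,2S,5R)-8-phenylmenthyl (6E,14E)-16-(benzoyloxy)-10-hydroxy-2,6,10,14-tetramethyl-3-oxohexadeca-6,14-dien-11-ynoate | O=C(OC/C=C(\C)CC#CC(C)(O)CC/C=C(\C)CCC(=O)C(C)C(=O)O[C@@H]1C[C@H](C)CC[C@H]1C(C)(C)c1ccccc1)c1ccccc1
F3 | step 10 | (1R,2S,5R)-8-phenylmenthyl (6E,14E)-16-(benzoyloxy)-2-bromo-10-hydroxy-2,6,10,14-tetramethyl-3-oxohexadeca-6,14-dien-11-ynoate | O=C(OC/C=C(\C)CC#CC(C)(O)CC/C=C(\C)CCC(=O)C(C)(Br)C(=O)O[C@@H]1C[C@H](C)CC[C@H]1C(C)(C)c1ccccc1)c1ccccc1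
F4 | step 10 | (1R,2S,5R)-8-phenylmenthyl 15-(benzoyloxy)-8-hydroxy-3-oxolabda-9(11),13E-dien-19-oate (C8 and C9=C11 geometry not defined) | O=C(OC/C=C(\C)CC=C1C(C)(O)CC[C@H]2[C@@](C)(C(=O)O[C@@H]3C[C@H](C)CC[C@H]3C(C)(C)c3ccccc3)C(=O)CC[C@]12C)c1ccccc1
F5 | step 5 | (2E,10E)-12-(tert-butyldimethylsilyloxy)-7-hydroxy-3,7,11-trimethyldodeca-2,10-dien-5-yn-1-yl benzoate | CC(C)(C)[Si](C)(C)OC/C(C)=C/CCC(C)(O)C#CC/C(C)=C/COC(=O)c1ccccc1
F6 | step 5 | (2E,10E)-12-(tert-butyldimethylsilyloxy)-7-(methoxycarbonyloxy)-3,7,11-trimethyldodeca-2,10-dien-5-yn-1-yl benzoate | CC(C)(C)[Si](C)(C)OC/C(C)=C/CCC(C)(OC(=O)OC)C#CC/C(C)=C/COC(=O)c1ccccc1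
F7 | step 5 | (2E,10E)-12-(tert-butyldimethylsilyloxy)-3,7,11-trimethyldodeca-2,5,6,10-tetraen-1-yl benzoate | CC(C)(C)[Si](C)(C)OC/C(C)=C/CCC(C)=C=CC/C(C)=C/COC(=O)c1ccccc1
F8 | step 11 | (1R,2S,5R)-8-phenylmenthyl 15-(benzoyloxy)-3-hydroxylabda-8,13E-dien-19-oate (C3 configuration not defined) | O=C(OC/C=C(\C)CCC1=C(C)CC[C@H]2[C@@](C)(C(=O)O[C@@H]3C[C@H](C)CC[C@H]3C(C)(C)c3ccccc3)C(O)CC[C@]12C)c1ccccc1
F9 | step 11 | (1R,2S,5R)-8-phenylmenthyl 15-(benzoyloxy)-3-(phenoxythiocarbonyloxy)labda-8,13E-dien-19-oate | O=C(OC/C=C(\C)CCC1=C(C)CC[C@H]2[C@@](C)(C(=O)O[C@@H]3C[C@H](C)CC[C@H]3C(C)(C)c3ccccc3)C(OC(=S)Oc3ccccc3)CC[C@]12C)c1ccccc1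
A1 | direct plan | 2,6-dimethyl-1,4-benzoquinone | CC1=CC(=O)C=C(C)C1=O
A2 | direct plan | (E)-tert-butyldimethyl(penta-2,4-dien-1-yloxy)silane | C=C/C=C/CO[Si](C)(C)C(C)(C)C
A3 | direct plan | cis-fused ene-dione Diels–Alder adduct (4aR,5R,8aS)-5-[(tert-butyldimethylsilyloxy)methyl]-2,8a-dimethyl-4a,5,8,8a-tetrahydronaphthalene-1,4-dione | O=C1C(C)=CC(=O)[C@@H]2[C@H](CO[Si](C)(C)C(C)(C)C)C=CC[C@]12C
A4 | direct plan | C9 enol triflate of the trans-decalin 2-(trimethylsilyl)ethyl ester (C8=C9 alkene, 4α-ester, 5α-H, 10β-methyl) | O=S(=O)(OC1=C(C)CC[C@H]2[C@H](C(=O)OCC[Si](C)(C)C)CCC[C@]12C)C(F)(F)F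
A5 | direct plan | 2-(trimethylsilyl)ethyl 15-(tert-butyldimethylsilyloxy)-18-norlabda-8,13E-dien-19-oate (C4–H ester) | CC(C)(C)[Si](C)(C)OC/C=C(\C)CCC1=C(C)CC[C@H]2[C@H](C(=O)OCC[Si](C)(C)C)CCC[C@]12C
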